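## Analysis of the target

Target 27, 3-{[5,7-dihydroxy-2,2-dimethyl-6-(2-methylpropanoyl)-2H-chromen-8-yl]methyl}-6-ethyl-4-hydroxy-5-methyl-2H-pyran-2-one, joins a 2,2-dimethyl-2H-chromene and a 4-hydroxy-2H-pyran-2-one through one methylene carbon bonded to chromene C8 and pyranone C3. The benzene ring of the chromene is hexasubstituted: O1 on C8a, C4 on C4a, hydroxyls on C5 and C7, the 2-methylpropanoyl group on C6 and the bridge on C8. There is no stereocentre, and the only geometric element, the C3=C4 alkene, is held cis by the ring, so the whole problem is one of regiochemistry. The sensitive parts are the chromene (a tertiary allylic aryl ether at O1–C2 and an electron-rich styrene-type alkene), the methylene bridge between two enol-type π systems (prone to acid-induced fragmentation), the pyranone as a vinylogous acid (C- versus O-alkylation) and the free phenols. The difficulty is to place three different carbon substituents around a 1,3,5-trioxygenated ring in which C6 and C8 are both flanked by two oxygens and are electronically almost alike. The strategy rests on one feature: O1 and C4 sit on the neighbouring ring carbons C8a and C4a, and the oxygen on C5 lies beside C4a. The C8a–C4a bond can therefore be the triple bond of an aryne that the C5 alkoxy group polarises, and O1, C2 with its two methyls, C3 and C4 map onto one five-carbon enal.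

## Retrosynthetic reasoning

**27 to 25.** The two O–CH3 bonds at C5 and C7 are cut last, so 27 goes back to the bis(methyl ether) 25. Methyl is chosen because it survives an aryne, organolithium reagents, a chloroiminium electrophile and a hydride donor alike. In 25 both ethers lie ortho to the C6 ketone and are flanked on both sides, which is where a Lewis acid cleaves them at low temperature. The forward step must cleave both ethers without ionising the O1–C2 bond or the bridge.

**25 to 18 and 23.** The bond between the bridging carbon and pyranone C3 is cut, and the bridging carbon is traced back to an aldehyde carbon on C8 of 18. Cutting on the pyranone side means the bond is made by condensation at the most acidic carbon of 23 followed by conjugate reduction, so O-alkylation and double alkylation of 23 cannot occur. The forward step must form the alkylidene 24 and reduce it before a second molecule of 23 adds.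

**23 to 20 and 21, and 20 to 19.** In 23 the C4–C5 bond and the lactone O1–C2 bond are cut. This gives a three-carbon unit with two acylating ends, 21, and the enol form of the symmetrical ketone 19, used as silyl enol ether 20. Because 19 is symmetrical, 20 is a single constitutional isomer, and the ethyl group on C6 and the methyl group on C5 follow without any regiochemical decision.

**18 to 13 and 14.** The C6–acyl bond is cut to an aryl anion at C6 and the acyl donor 14. Once C8 carries the formyl carbon, C6 bears the only hydrogen left on the benzene ring and lies between two methoxy groups, the best arrangement for directed lithiation. The position of the acyl group therefore needs no further choice. The forward step must mask the aldehyde in the flask (15), lithiate (16) and transfer exactly one acyl group (17).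

**13 to 11.** The C8–CHO bond is cut. The one-carbon electrophile is introduced first because the position it should prefer on steric grounds, C8, is the position where the bridge is needed. Had the bulkier acyl group been introduced first, the same preference would have worked against the route.

**11 to 6 and 7.** Three bonds of the pyran ring are cut at once: C4a–C4, C8a–O1 and O1–C2. This leaves aryne 8, released from the silyl triflate 6, and the enal 7, which supplies C2 with both methyls, C3, C4 and O1. The cut is made here because it removes the whole heterocycle in one operation and leaves an aromatic piece with the oxygen pattern of 1. The forward reaction must add the carbonyl oxygen to the aryne carbon that becomes C8a and the carbonyl carbon to the one that becomes C4a (9), open to 10 and close the ring.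

**6 to 3, 2 and 1.** The O–S bond and the C–Si bond of 6 are cut. The silyl group is taken back to the oxygen of 3, from which it migrates to carbon after bromine–lithium exchange, and the bromine of 2 is traced back to ortho-bromination of 1. Three standard operations thus lead from 1 to the aryne precursor.

## Alternatives that were turned down

**Alternative 1:** The benzene ring is cut at C7–C8 and C5–C6 (chromene numbering). The pieces are the bicyclic anhydride 2,2,8-trimethyl-2H-pyrano[4,3-b]pyran-5,7(8H)-dione (A2) and the ynone 1-ethoxy-4-methylpent-1-yn-3-one (A3). The anhydride A2 already holds the dimethylpyran ring.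
- Forward key step: the anion of A2 at its methyl-bearing carbon adds in conjugate fashion to A3, the allenolate carbon of the adduct is acylated by the anhydride carbonyl attached to C4a, and loss of carbon dioxide aromatises the ring. The product is 1-(7-ethoxy-5-hydroxy-2,2,8-trimethyl-2H-chromen-6-yl)-2-methylpropan-1-one (A1).
- For: every substituent of the benzene ring of A1 is placed by construction, the acyl group is on C6 with certainty, and no isomers have to be separated. On this point it is stronger than the chosen strategy.
- Against: A1 carries an unfunctionalised methyl group on C8. Turning it into the bridge needs benzylic functionalisation in a molecule with an electron-rich alkene and a free phenol, where radical halogenation would attack C3=C4 or the ring. The ethyl ether on C7 must still be cleaved, and neither A2 (a labile enol-ether anhydride) nor A3 is commercial.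
- Comparison: the chosen strategy takes the aromatic ring from 1, brings in the C8 carbon at the aldehyde oxidation state so that the bridge follows in one step, and is much shorter.

**Alternative 2:** The pyranone O1–C6 bond is cut, so the pyranone is built last. The open-chain precursor is the benzylated β-keto ester tert-butyl 2-{[5,7-dimethoxy-2,2-dimethyl-6-(2-methylpropanoyl)-2H-chromen-8-yl]methyl}-4-methyl-3-oxohept-5-ynoate (A5). Ring closure of A5 leads to the 2-alkoxy-4-pyranone A4.
- Forward key step: base isomerises the alkynyl ketone of A5 to the allenyl ketone, and the ester enolate oxygen adds to the central allene carbon. The product is 2-tert-butoxy-3-{[5,7-dimethoxy-2,2-dimethyl-6-(2-methylpropanoyl)-2H-chromen-8-yl]methyl}-6-ethyl-5-methyl-4H-pyran-4-one (A4). A4 must then lose the tert-butyl group and both methyl groups.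
- For: the bond from the bridge to pyranone C3 exists before the heterocycle does, so C- versus O-alkylation of a pyranone never arises, and the closure to A4 is intramolecular.
- Against: it leaves the hard part unsolved. A5 still requires the fully substituted chromene with the acyl group on C6 and a halomethyl group on C8. The doubly activated C–H of A5 between ketone and ester is removed first, which hinders the second deprotonation that the alkyne-to-allene shift needs. Acid removal of the tert-butyl group from A4 has to spare the chromene, and the step count is higher.
- Comparison: the two routes are equal in the final ether cleavage, which A4 needs as much as 25 does. The chosen route makes 23 in two steps from 19 and attaches it in one.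

**Alternative 3:** The C3=C4 alkene of the chromene is cut, giving the diene 1-[3-ethenyl-2,6-dihydroxy-4-(2-methylbut-3-en-2-yloxy)phenyl]-2-methylpropan-1-one (A7).
- Forward key step: the second-generation Grubbs catalyst closes A7 by ring-closing metathesis, with loss of ethylene, to 1-(5,7-dihydroxy-2,2-dimethyl-2H-chromen-6-yl)-2-methylpropan-1-one (A6). A6 would then be joined to 23 through a one-carbon electrophile at C8.
- For: the acyl group is in place from the start, C8 is the only free ring position of A6, and no protecting group has to be removed at the end. On the C6/C8 question and on the end game it is stronger than the chosen strategy.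
- Against: A7 needs a 1,1-dimethylallyl ether on one particular oxygen of three and a vinyl group on one particular neighbouring carbon. Tertiary allylic aryl ethers cannot be made by simple substitution, undergo aromatic Claisen rearrangement on gentle heating and ionise easily. The gem-dimethyl group beside the reacting alkene slows metathesis, and several steps are spent on a ring that 7 delivers in one.
- Comparison: the chosen strategy forms three bonds from two simple components, with the positions of O1 and C4 fixed by the methoxy group beside the aryne.

Key step: step 4

Remark: C6 and C8 of 11 are electronically alike. The route assumes that the first electrophile enters at C8, the less shielded position, because O1 is tied back in the pyran ring whereas C6 lies between two methoxy groups. The fallback for step 5 covers the opposite case.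

## Route

Step 1
Reactants: 1 3,5-dimethoxyphenol
Product: 2 2-bromo-3,5-dimethoxyphenol
Conditions: NBS, CH2Cl2, −78 °C to rt
Reagents that add atoms: N-bromosuccinimide, O=C1CCC(=O)N1Br
Why: Electrophilic aromatic bromination of a strongly activated phenol with one equivalent of reagent at low temperature should stop at the monobromide; the two positions ortho to the hydroxyl are equivalent, and the isomer brominated between the two methoxy groups, if formed, is removed by chromatography.

Step 2
Reactants: 2 2-bromo-3,5-dimethoxyphenol
Product: 3 (2-bromo-3,5-dimethoxyphenoxy)trimethylsilane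
Conditions: HMDS, THF, 65 °C; concentrate
Reagents that add atoms: hexamethyldisilazane, C[Si](C)(C)N[Si](C)(C)C
Why: O-Silylation of a phenol by a silazane, driven by loss of a volatile amine by-product, should give the silyl ether free of salts, so that the crude product can be used directly.

Step 3
Reactants: 3 (2-bromo-3,5-dimethoxyphenoxy)trimethylsilane
Product: 6 3,5-dimethoxy-2-(trimethylsilyl)phenyl trifluoromethanesulfonate, via aryllithium 4 (not isolated), via lithium 2-silylphenolate 5 (not isolated)
Conditions: n-BuLi, THF, −100 to −80 °C; then Tf2O, −100 °C to rt
Reagents that add atoms: trifluoromethanesulfonic anhydride, O=S(=O)(OS(=O)(=O)C(F)(F)F)C(F)(F)F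
Why: Bromine–lithium exchange is faster than any deprotonation at −100 °C; aryllithium 4 takes the silyl group from the neighbouring oxygen (anionic 1,3 O-to-C shift, retro-Brook rearrangement) to give phenolate 5, which is sulfonylated on oxygen.

Step 4
Reactants: 6 3,5-dimethoxy-2-(trimethylsilyl)phenyl trifluoromethanesulfonate; 7 3-methylbut-2-enal
Product: 11 5,7-dimethoxy-2,2-dimethyl-2H-chromene, via 3,5-dimethoxybenzyne 8 (not isolated), via benzoxete 9 (not isolated), via ortho-quinone methide 10 (not isolated)
Conditions: CsF, MeCN, rt; 6 added slowly to 7 (excess)
Reagents that add atoms: none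
Why: Fluoride attacks silicon in 6 and the ortho triflate leaves, giving aryne 8 under neutral conditions at room temperature. The carbonyl oxygen of 7 adds to the aryne carbon that carried the triflate, remote from the flanking methoxy group, because this places the developing aryl anion on the carbon beside the inductively withdrawing C–OMe bond and is also the less hindered end; the anion then closes on the oxocarbenium carbon to benzoxete 9, a formal [2+2] cycloaddition. Thermal 4π electrocyclic opening of 9 gives ortho-quinone methide 10, and the isomer with the vinyl group cis to the ring carbonyl closes by a thermal disrotatory oxa-6π electrocyclisation that forms O1–C2 and the 2H-pyran ring, with rearomatisation as the driving force. The closest known reaction type is the aryne–aldehyde [2+2] and ring-opening route to ortho-quinone methides, which with α,β-unsaturated aldehydes ends in 2H-chromenes; the last stage is the same electrocyclisation that operates in phenol–enal chromene syntheses. No stereocentre is formed, since C2 carries two methyl groups and the stereocentre of 9 is lost on ring opening. The step needs regioselective addition to the unsymmetrical aryne, which the methoxy group next to the triple bond secures, and it needs ring closure of 10 to outrun capture by a second aryne, which slow addition of 6 to an excess of 7 secures.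

Step 5
Reactants: 11 5,7-dimethoxy-2,2-dimethyl-2H-chromene
Product: 13 5,7-dimethoxy-2,2-dimethyl-2H-chromene-8-carbaldehyde, via aryl iminium salt 12 (not isolated)
Conditions: POCl3, DMF, 0 °C to rt; then H2O
Reagents that add atoms: N,N-dimethylformamide, CN(C)C=O; water, O
Why: Vilsmeier–Haack formylation of a trialkoxybenzene; C8 and C6 are each ortho or para to all three oxygens, and the bulky chloroiminium ion should prefer C8, which is flanked by the tied-back ring oxygen instead of two methoxy groups. The alkene carbon C3 is shielded by the neighbouring gem-dimethyl group, and any C6 isomer is separated by chromatography.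

Step 6
Reactants: 13 5,7-dimethoxy-2,2-dimethyl-2H-chromene-8-carbaldehyde; 14 N-methoxy-N,2-dimethylpropanamide
Product: 18 5,7-dimethoxy-2,2-dimethyl-6-(2-methylpropanoyl)-2H-chromene-8-carbaldehyde, via amino alkoxide 15 (not isolated), via aryllithium 16 (not isolated), via tetrahedral adduct 17 (not isolated)
Conditions: lithium 4-methylpiperazin-1-ide (from 1-methylpiperazine, n-BuLi), THF, −20 °C; n-BuLi, TMEDA, −20 to 0 °C; 14 (excess), −78 °C to rt; aq. NH4Cl
Reagents that add atoms: none
Why: Lithium 4-methylpiperazin-1-ide adds to the aldehyde and masks it as α-amino alkoxide 15, which is inert to n-BuLi; directed ortho-metalation then removes the only hydrogen left on the benzene ring, at C6 between two methoxy groups, to give 16. Acylation by the Weinreb amide (Weinreb ketone synthesis) stops at chelated adduct 17, and aqueous work-up releases ketone and aldehyde together.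

Step 7
Reactants: 19 pentan-3-one
Product: 20 (Z)-trimethyl(pent-2-en-3-yloxy)silane
Conditions: TMSOTf, Et3N, CH2Cl2, 0 °C
Reagents that add atoms: trimethylsilyl trifluoromethanesulfonate, C[Si](C)(C)OS(=O)(=O)C(F)(F)F
Why: Soft enolisation (silyl triflate activation, amine deprotonation) of a symmetrical ketone gives one constitutional isomer; the Z isomer is expected to predominate, and the geometry is irrelevant because it is lost in the next step.

Step 8
Reactants: 20 (Z)-trimethyl(pent-2-en-3-yloxy)silane; 21 propanedioyl dichloride
Product: 23 6-ethyl-4-hydroxy-5-methyl-2H-pyran-2-one, via keto acid chloride 22 (not isolated)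
Conditions: Et2O, −78 °C to rt
Reagents that add atoms: none
Why: Acylative annulation of a silyl enol ether with malonyl dichloride: C-acylation with loss of the silyl group gives 22, whose ketone enol oxygen closes on the second acid chloride (lactonisation), and tautomerisation gives the 4-hydroxy-2-pyranone.

Step 9
Reactants: 18 5,7-dimethoxy-2,2-dimethyl-6-(2-methylpropanoyl)-2H-chromene-8-carbaldehyde; 23 6-ethyl-4-hydroxy-5-methyl-2H-pyran-2-one
Product: 25 3-{[5,7-dimethoxy-2,2-dimethyl-6-(2-methylpropanoyl)-2H-chromen-8-yl]methyl}-6-ethyl-4-hydroxy-5-methyl-2H-pyran-2-one, via arylidene pyrandione 24 (not isolated)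
Conditions: L-proline (cat.), Hantzsch ester (diethyl 2,6-dimethyl-1,4-dihydropyridine-3,5-dicarboxylate), CH2Cl2, rt
Reagents that add atoms: none
Why: Organocatalytic three-component reductive alkylation: proline-catalysed Knoevenagel condensation at C3 of 23 gives the electron-poor alkene 24, which takes up hydride from the dihydropyridine much faster than the aldehyde or the hindered ketone does. Only C-monoalkylation is possible by this mechanism.

Step 10
Reactants: 25 3-{[5,7-dimethoxy-2,2-dimethyl-6-(2-methylpropanoyl)-2H-chromen-8-yl]methyl}-6-ethyl-4-hydroxy-5-methyl-2H-pyran-2-one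
Product: 27 3-{[5,7-dihydroxy-2,2-dimethyl-6-(2-methylpropanoyl)-2H-chromen-8-yl]methyl}-6-ethyl-4-hydroxy-5-methyl-2H-pyran-2-one, via dichloroboryl ester 26 (not isolated)
Conditions: BCl3 (excess), CH2Cl2, −78 to 0 °C; then H2O
Reagents that add atoms: none
Why: Lewis-acid cleavage of aryl methyl ethers: both methoxy groups are ortho to the C6 ketone and flanked on both sides, hence twisted out of conjugation and basic, so boron coordination and chloride attack at methyl should remove both at low temperature. The low temperature spares the O1–C2 bond and the bridge, and the boron–oxygen bonds of 26 are hydrolysed on work-up.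

## Compound list

1 | 3,5-dimethoxyphenol | COc1cc(O)cc(OC)c1 | starting material
2 | 2-bromo-3,5-dimethoxyphenol | COc1cc(O)c(Br)c(OC)c1 | intermediate
3 | (2-bromo-3,5-dimethoxyphenoxy)trimethylsilane | COc1cc(O[Si](C)(C)C)c(Br)c(OC)c1 | intermediate
4 | [2,4-dimethoxy-6-(trimethylsilyloxy)phenyl]lithium | COc1cc(O[Si](C)(C)C)c([Li])c(OC)c1 | intermediate (not isolated)
5 | lithium 3,5-dimethoxy-2-(trimethylsilyl)phenolate | COc1cc([O-])c([Si](C)(C)C)c(OC)c1.[Li+] | intermediate (not isolated)
6 | 3,5-dimethoxy-2-(trimethylsilyl)phenyl trifluoromethanesulfonate | COc1cc(OC)c([Si](C)(C)C)c(OS(=O)(=O)C(F)(F)F)c1 | intermediate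
7 | 3-methylbut-2-enal | CC(C)=CC=O | starting material
8 | 3,5-dimethoxybenzyne (1,2-didehydro-3,5-dimethoxybenzene) | COC1=CC(OC)=CC#C1 | intermediate (not isolated)
9 | 3,5-dimethoxy-2-(2-methylprop-1-en-1-yl)-2H-1-benzoxete (racemic) | COc1cc(OC)c2C(C=C(C)C)Oc2c1 | intermediate (not isolated)
10 | (6Z)-3,5-dimethoxy-6-(3-methylbut-2-en-1-ylidene)cyclohexa-2,4-dien-1-one | COC1=CC(=O)/C(=C\C=C(C)C)C(OC)=C1 | intermediate (not isolated)
11 | 5,7-dimethoxy-2,2-dimethyl-2H-chromene | COc1cc(OC)c2C=CC(C)(C)Oc2c1 | intermediate
12 | N-[(5,7-dimethoxy-2,2-dimethyl-2H-chromen-8-yl)methylidene]-N-methylmethanaminium dichlorophosphate | CC1(C)C=Cc2c(OC)cc(OC)c(C=[N+](C)C)c2O1.[O-]P(=O)(Cl)Cl | intermediate (not isolated)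
13 | 5,7-dimethoxy-2,2-dimethyl-2H-chromene-8-carbaldehyde | CC1(C)C=Cc2c(OC)cc(OC)c(C=O)c2O1 | intermediate
14 | N-methoxy-N,2-dimethylpropanamide | CC(C)C(=O)N(C)OC | starting material
15 | lithium (5,7-dimethoxy-2,2-dimethyl-2H-chromen-8-yl)(4-methylpiperazin-1-yl)methanolate (racemic) | CC1(C)C=Cc2c(OC)cc(OC)c(C([O-])N3CCN(C)CC3)c2O1.[Li+] | intermediate (not isolated)
16 | lithium (6-lithio-5,7-dimethoxy-2,2-dimethyl-2H-chromen-8-yl)(4-methylpiperazin-1-yl)methanolate (racemic) | CC1(C)C=Cc2c(OC)c([Li])c(OC)c(C([O-])N3CCN(C)CC3)c2O1.[Li+] | intermediate (not isolated)
17 | dilithium 1-{5,7-dimethoxy-2,2-dimethyl-8-[(4-methylpiperazin-1-yl)oxidomethyl]-2H-chromen-6-yl}-1-[methoxy(methyl)amino]-2-methylpropan-1-olate (mixture of stereoisomers) | CC1(C)C=Cc2c(OC)c(C([O-])(C(C)C)N(C)OC)c(OC)c(C([O-])N3CCN(C)CC3)c2O1.[Li+].[Li+] | intermediate (not isolated)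
18 | 5,7-dimethoxy-2,2-dimethyl-6-(2-methylpropanoyl)-2H-chromene-8-carbaldehyde | CC1(C)C=Cc2c(OC)c(C(=O)C(C)C)c(OC)c(C=O)c2O1 | intermediate
19 | pentan-3-one | CCC(=O)CC | starting material
20 | (Z)-trimethyl(pent-2-en-3-yloxy)silane | C/C=C(/CC)O[Si](C)(C)C | intermediate
21 | propanedioyl dichloride (malonyl dichloride) | O=C(Cl)CC(=O)Cl | starting material
22 | 4-methyl-3,5-dioxoheptanoyl chloride (racemic) | CCC(=O)C(C)C(=O)CC(=O)Cl | intermediate (not isolated)
23 | 6-ethyl-4-hydroxy-5-methyl-2H-pyran-2-one | CCc1oc(=O)cc(O)c1C | intermediate
24 | 3-{[5,7-dimethoxy-2,2-dimethyl-6-(2-methylpropanoyl)-2H-chromen-8-yl]methylidene}-6-ethyl-5-methyl-2H-pyran-2,4(3H)-dione (mixture of double-bond isomers) | CCC1=C(C)C(=O)C(=Cc2c(OC)c(C(=O)C(C)C)c(OC)c3c2OC(C)(C)C=C3)C(=O)O1 | intermediate (not isolated)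
25 | 3-{[5,7-dimethoxy-2,2-dimethyl-6-(2-methylpropanoyl)-2H-chromen-8-yl]methyl}-6-ethyl-4-hydroxy-5-methyl-2H-pyran-2-one | CCc1oc(=O)c(Cc2c(OC)c(C(=O)C(C)C)c(OC)c3c2OC(C)(C)C=C3)c(O)c1C | intermediate
26 | 3-{[5,7-bis(dichloroboryloxy)-2,2-dimethyl-6-(2-methylpropanoyl)-2H-chromen-8-yl]methyl}-4-(dichloroboryloxy)-6-ethyl-5-methyl-2H-pyran-2-one (formal structure of the boron-bound product) | CCc1oc(=O)c(Cc2c(OB(Cl)Cl)c(C(=O)C(C)C)c(OB(Cl)Cl)c3c2OC(C)(C)C=C3)c(OB(Cl)Cl)c1C | intermediate (not isolated)
27 | 3-{[5,7-dihydroxy-2,2-dimethyl-6-(2-methylpropanoyl)-2H-chromen-8-yl]methyl}-6-ethyl-4-hydroxy-5-methyl-2H-pyran-2-one | CCc1oc(=O)c(Cc2c(O)c(C(=O)C(C)C)c(O)c3c2OC(C)(C)C=C3)c(O)c1C | target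

## Step count and least certain steps

Total: 10 steps. Longest linear sequence: 8 steps (steps 1 to 6, 9 and 10); the pyranone branch (steps 7 and 8) is two steps.

**Step 4 (key step).** The ortho-quinone methide may be captured by a second aryne in a [4+2] addition before it cyclises. The aryl anion formed after oxygen attack may also be protonated by the acidic γ-hydrogens of the enal or by the solvent before it closes, and fluoride may cause self-condensation of the enal. Fallback: set out from 1 and 7 and condense them directly (pyridine, 140 °C, or ethylenediammonium diacetate in hot toluene). The ortho carbon of the phenol adds to the enal and dehydration gives the same intermediate 10, which closes to 11, where the route is rejoined. No new compound is involved.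

**Step 5.** The electrophile may enter at C6 instead of C8, or attack the alkene at C3, so that the wrong aldehyde predominates. Fallback: set out from 11 and reverse the order of the two substitutions, so that the same site preference is used productively. Friedel–Crafts acylation with 2-methylpropanoyl chloride and SnCl4 in CH2Cl2 at −78 °C should then give 1-(5,7-dimethoxy-2,2-dimethyl-2H-chromen-6-yl)-2-methylpropan-1-one F1. Vilsmeier–Haack formylation of F1 at C8, then the only free ring position, returns to the route at 18.

**Step 6.** The masking of the aldehyde may be incomplete, so that n-BuLi adds to it. Lithiation at the crowded C6 may be slow, and the hindered aryllithium may deprotonate the amide instead of adding to it. Fallback: set out from 13 and reduce it with NaBH4 to (5,7-dimethoxy-2,2-dimethyl-2H-chromen-8-yl)methanol F2, whose lithium alkoxide needs no protection. Lithiation at C6 with excess n-BuLi and TMEDA and addition to 2-methylpropanal should give 1-[8-(hydroxymethyl)-5,7-dimethoxy-2,2-dimethyl-2H-chromen-6-yl]-2-methylpropan-1-ol F3. Oxidation of both benzylic alcohols with Dess–Martin periodinane returns to the route at 18.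

**Step 9.** Condensation of the di-ortho-substituted aldehyde may be slow, and conjugate addition of a second pyranone to the alkylidene intermediate may outrun hydride transfer. Fallback: set out from 18 and reduce the aldehyde selectively (NaBH4, MeOH, −20 °C; the twisted, doubly flanked ketone is much less reactive) to 1-[8-(hydroxymethyl)-5,7-dimethoxy-2,2-dimethyl-2H-chromen-6-yl]-2-methylpropan-1-one F4. Ionisation of F4 with catalytic p-toluenesulfonic acid gives a benzylic cation stabilised by three oxygens, which alkylates 23 at C3 in a Friedel–Crafts-type reaction and returns to the route at 25.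

**Step 10.** Cleavage may stop after the first ether, once the only ketone is tied up in a boron chelate. Longer exposure to the Lewis acid may ionise the O1–C2 bond or fragment the methylene bridge. Fallback: set out from 18 and cleave the ethers before the bridge exists. In 18 the 7-methoxy group lies between two carbonyl groups and the 5-methoxy group beside the ketone, so each ether has a carbonyl oxygen of its own to hold the boron. Brief treatment with BCl3 at −78 °C should therefore give 5,7-dihydroxy-2,2-dimethyl-6-(2-methylpropanoyl)-2H-chromene-8-carbaldehyde F5. The proline and Hantzsch ester reductive alkylation of 23 with F5 then forms the bridge last under neutral conditions and reaches the route at 27.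

## Further compounds

F0 | step 4 | none | none
F1 | step 5 | 1-(5,7-dimethoxy-2,2-dimethyl-2H-chromen-6-yl)-2-methylpropan-1-one | CC1(C)C=Cc2c(OC)c(C(=O)C(C)C)c(OC)cc2O1
F2 | step 6 | (5,7-dimethoxy-2,2-dimethyl-2H-chromen-8-yl)methanol | CC1(C)C=Cc2c(OC)cc(OC)c(CO)c2O1
F3 | step 6 | 1-[8-(hydroxymethyl)-5,7-dimethoxy-2,2-dimethyl-2H-chromen-6-yl]-2-methylpropan-1-ol (racemic) | CC1(C)C=Cc2c(OC)c(C(O)C(C)C)c(OC)c(CO)c2O1
F4 | step 9 | 1-[8-(hydroxymethyl)-5,7-dimethoxy-2,2-dimethyl-2H-chromen-6-yl]-2-methylpropan-1-one | CC1(C)C=Cc2c(OC)c(C(=O)C(C)C)c(OC)c(CO)c2O1
F5 | step 10 | 5,7-dihydroxy-2,2-dimethyl-6-(2-methylpropanoyl)-2H-chromene-8-carbaldehyde | CC1(C)C=Cc2c(O)c(C(=O)C(C)C)c(O)c(C=O)c2O1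
A1 | alternative 1 | 1-(7-ethoxy-5-hydroxy-2,2,8-trimethyl-2H-chromen-6-yl)-2-methylpropan-1-one | CCOc1c(C)c2OC(C)(C)C=Cc2c(O)c1C(=O)C(C)C
A2 | alternative 1 | 2,2,8-trimethyl-2H-pyrano[4,3-b]pyran-5,7(8H)-dione (racemic) | CC1C(=O)OC(=O)C2=C1OC(C)(C)C=C2
A3 | alternative 1 | 1-ethoxy-4-methylpent-1-yn-3-one | CCOC#CC(=O)C(C)C
A4 | alternative 2 | 2-tert-butoxy-3-{[5,7-dimethoxy-2,2-dimethyl-6-(2-methylpropanoyl)-2H-chromen-8-yl]methyl}-6-ethyl-5-methyl-4H-pyran-4-one | CCc1oc(OC(C)(C)C)c(Cc2c(OC)c(C(=O)C(C)C)c(OC)c3c2OC(C)(C)C=C3)c(=O)c1C
A5 | alternative 2 | tert-butyl 2-{[5,7-dimethoxy-2,2-dimethyl-6-(2-methylpropanoyl)-2H-chromen-8-yl]methyl}-4-methyl-3-oxohept-5-ynoate (mixture of stereoisomers) | CC#CC(C)C(=O)C(Cc1c(OC)c(C(=O)C(C)C)c(OC)c2c1OC(C)(C)C=C2)C(=O)OC(C)(C)C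
A6 | alternative 3 | 1-(5,7-dihydroxy-2,2-dimethyl-2H-chromen-6-yl)-2-methylpropan-1-one | CC(C)C(=O)c1c(O)cc2OC(C)(C)C=Cc2c1O
A7 | alternative 3 | 1-[3-ethenyl-2,6-dihydroxy-4-(2-methylbut-3-en-2-yloxy)phenyl]-2-methylpropan-1-one | CC(C)C(=O)c1c(O)cc(OC(C)(C)C=C)c(C=C)c1O
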